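(All runs stem from a simulated flask from invented constants.)

The trap in these tables is that [substrate] looks like one setting among several, yet partner and catalyst are charged on it, so at fixed equivalents and mol% a richer flask is richer in all three. Take the catalyst as coming back, and freeze [catalyst] at its charge. Then, if the step is first order in substrate, partner and catalyst, a flask with e equivalents and product fraction y obeys ln[(e − y)/(e(1 − y))] = (e − 1)pt, where p, its pace, is k[catalyst][substrate] at the charge.

| flask | substrate | partner | catalyst | temperature | remark | time |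
|---|---|---|---|---|---|---|
| alder | 34 mM | 1.2 equiv | 1 mol% | 15 °C | run made earlier |  |
| elm | 47 mM | 1.2 equiv | 1 mol% | 35 °C | run made earlier |  |
| oak | 48 mM | 1.2 equiv | 1 mol% | 15 °C | run made earlier |  |
| birch | 37 mM | 1.2 equiv | 0.56 mol% | 35 °C | run made earlier |  |
| amber | 37 mM | 1.20 equiv | 0.5 mol% | 20 °C |  | 10 h |
| violet | 37 mM | 1.20 equiv | 0.6 mol% | 50 °C |  | 10 h |
| teal | 60 mM | 3.60 equiv | 1 mol% | 50 °C |  | 10 h |
| green | 37 mM | 1.20 equiv | 1 mol% | 50 °C |  | 10 h |

| run | time / h | product / % |
|---|---|---|
| alder | 5.00 | 3.0 |
| alder | 8.00 | 5.5 |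
| alder | 15.0 | 7.7 |
| alder | 30.0 | 15.5 |
| alder | 60.0 | 27.5 |
| elm | 2.00 | 7.5 |
| elm | 3.00 | 14.3 |
| elm | 6.00 | 21.8 |
| elm | 10.0 | 34.6 |
| elm | 20.0 | 47.7 |
| oak | 12.0 | 14.1 |
| oak | 25.0 | 24.9 |
| oak | 30.0 | 30.0 |
| oak | 50.0 | 37.9 |
| oak | 60.0 | 45.9 |
| birch | 2.00 | 3.5 |
| birch | 3.00 | 4.0 |
| birch | 6.00 | 8.3 |
| birch | 10.0 | 14.3 |
| birch | 20.0 | 23.6 |

(readings scatter by 1 percentage point)

1. the flasks by amount of product, in percent of the substrate charged, highest first, at 10 h (amber / violet / teal / green)
2. the amount of product, in percent of the substrate charged of the flask you put first, at 10 h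
3. the amount of product, in percent of the substrate charged of the flask you put last, at 10 h

- the numbers in the tables scatter by 1 percentage point (one standard deviation)

Take concentration first. By hand, at fixed equivalents and mol%, p goes with [substrate] squared, so oak should outrun alder by 1.99. The last readings give paces of 0.0110 h⁻¹ for oak and 0.00511 h⁻¹ for alder, a ratio of 2.15.

Catalyst next: with concentration counted, elm should outrun birch by 2.88, and their last readings give 0.0354 h⁻¹ over 0.0126 h⁻¹, a ratio of 2.81.

Temperature: with both corrected, elm over oak is 3.35, which reads as an activation energy of 44.6 kJ mol⁻¹. Going to 50 °C is an extrapolation beyond the runs, and I scale it from elm; amber, at 20 °C, I scale from oak.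

Partner was varied by no run, so its first order is an assumption. It enters through e, substrate being the limiting reagent at 1.20 equiv and 3.60 equiv.

So teal's pace, k[catalyst][substrate], is 0.129 h⁻¹. At 10 h my reckoning gives teal 97.5%, green 38.3%, violet 26.7% and amber 5.14%.

The forecast, from its own fits, gave the same order as mine, teal > green > violet > amber, with 97% for teal and 5% for amber, and warned: “Teal relies on an untested partner order”.

The flasks give teal > green > violet > amber: teal 92.3%, green 36.9%, violet 25.9%, amber 5.23%.

    substrate ⇌ dormant form (K = 0.670, k = 0.0960 h⁻¹, Ea = 114 kJ mol⁻¹, ΔH = −51.0 kJ mol⁻¹)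
    substrate + partner + catalyst → catalyst + product (k = 4700 L² mol⁻² h⁻¹, Ea = 51.0 kJ mol⁻¹)
    (constants at 50 °C)

In teal, with the concentrations as charged, substrate has a half-life of 1.1 h by the product step, shorter than the 7.2 h by the forward step to the dormant form taken alone. Teal's pace gave 97.5% of product, and at 10 h the flask holds 92.3% product, 5.68% dormant form and 2.1% substrate.

Now take teal at 15 mM of substrate, with its equivalents and mol% held. By my reckoning the pace falls with the square to 0.00808 h⁻¹, which gives 24.5%. The computed flask holds 23.7% product, with 30.0% dormant form and 46.3% substrate.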